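The α-methylene-γ-butyrolactone is disconnected at the C7–C11 bond (lactone α-carbon to ring-fusion carbon). In the forward sense an acrylate ester on O6 of a ten-membered (6R,7R,8R,9R)-7,8-epoxide is triggered by a phosphine. The phosphonium enolate opens the trans-epoxide at C7, which in one operation closes the five-membered lactone ring, sets C7 by inversion, frees the C8 hydroxyl beside the C9 acetate and regenerates the exocyclic methylene. The step exploits the anti relationship of the C7–C11 bond and the C8–OH on the carbocycle, the signature of a trans-epoxide opening. The epoxy-cyclodecadiene comes from neryl acetate by Sharpless epoxidation and chromium-mediated ring closure.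

Key step: step 16

Remark: germacrane locants are used for the ring compounds (C6 bears the lactone oxygen, C7 is the ring-fusion carbon, C11/C13 the lactone α-carbon and its methylene, C14 the acyloxymethyl carbon); the target carries the (R)-2-methylbutanoate, and (R)-2-methylbutanoic acid is taken as a purchasable enantiopure acid.

Step 1
Reactants: 1 neryl acetate
Product: 2 racemic 6,7-epoxyneryl acetate
Conditions: mCPBA, NaHCO3, CH2Cl2, 0 °C
Reagents that add atoms: 3-chloroperoxybenzoic acid, O=C(OO)c1cccc(Cl)c1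
Why: Prilezhaev epoxidation should take the electron-rich terminal trisubstituted alkene in preference to the 2,3-alkene deactivated by the allylic acetoxy group; the racemic epoxide centre is destroyed in step 2.

Step 2
Reactants: 2 racemic 6,7-epoxyneryl acetate
Product: 4 (2Z)-3-methyl-6-oxohex-2-en-1-yl acetate, via diol 3 (not isolated)
Conditions: H5IO6, THF/H2O, 0 °C
Reagents that add atoms: none
Why: Acid-promoted hydration of the epoxide and Malaprade glycol cleavage by periodic acid should excise acetone and leave the C1 aldehyde with the Z-alkene untouched.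

Step 3
Reactants: 4 (2Z)-3-methyl-6-oxohex-2-en-1-yl acetate; 5 (triphenylphosphoranylidene)acetaldehyde
Product: 6 (2Z,6E)-3-methyl-8-oxoocta-2,6-dien-1-yl acetate
Conditions: PhMe, 80 °C
Reagents that add atoms: (triphenylphosphoranylidene)acetaldehyde 5, O=CC=P(c1ccccc1)(c1ccccc1)c1ccccc1
Why: Wittig olefination with the stabilised formyl ylide should give the E-enal, adding C10 and C14.

Step 4
Reactants: 6 (2Z,6E)-3-methyl-8-oxoocta-2,6-dien-1-yl acetate
Product: 7 (2Z,6Z)-7-iodo-3-methyl-8-oxoocta-2,6-dien-1-yl acetate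
Conditions: I2, K2CO3, DMAP (cat.), THF/H2O, 0 to 23 °C
Reagents that add atoms: iodine, II
Why: DMAP-mediated α-iodination of the enal (conjugate addition, iodination of the enolate, elimination of DMAP) should give the (Z)-α-iodoenal in which iodine is cis to the chain, the geometry later needed at C1=C10.

Step 5
Reactants: 7 (2Z,6Z)-7-iodo-3-methyl-8-oxoocta-2,6-dien-1-yl acetate
Product: 8 (2Z,6Z)-8-hydroxy-7-iodo-3-methylocta-2,6-dien-1-yl acetate
Conditions: NaBH4, CeCl3·7H2O, MeOH, −20 °C
Reagents that add atoms: none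
Why: Luche reduction should reduce the enal 1,2 to the C14 alcohol without touching the alkenyl iodide or the acetate.

Step 6
Reactants: 8 (2Z,6Z)-8-hydroxy-7-iodo-3-methylocta-2,6-dien-1-yl acetate; 9 (2R)-2-methylbutanoic acid
Product: 10 (2Z,6Z)-8-acetoxy-2-iodo-6-methylocta-2,6-dien-1-yl (2R)-2-methylbutanoate
Conditions: DCC, DMAP (cat.), CH2Cl2, 0 °C
Reagents that add atoms: (2R)-2-methylbutanoic acid 9, CC[C@@H](C)C(=O)O
Why: Steglich esterification installs the C14 ester of the target early; the stereocentre of the acid is bought in and is not touched.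

Step 7
Reactants: 10 (2Z,6Z)-8-acetoxy-2-iodo-6-methylocta-2,6-dien-1-yl (2R)-2-methylbutanoate
Product: 11 (2Z,6Z)-8-hydroxy-2-iodo-6-methylocta-2,6-dien-1-yl (2R)-2-methylbutanoate
Conditions: K2CO3 (cat.), MeOH, 0 °C
Reagents that add atoms: none
Why: Base-catalysed transesterification should remove the unhindered acetate markedly faster than the α-branched 2-methylbutanoate, freeing the C6 alcohol.

Step 8
Reactants: 11 (2Z,6Z)-8-hydroxy-2-iodo-6-methylocta-2,6-dien-1-yl (2R)-2-methylbutanoate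
Product: 12 (2Z,6Z)-2-iodo-6-methyl-8-oxoocta-2,6-dien-1-yl (2R)-2-methylbutanoate
Conditions: Dess–Martin periodinane, NaHCO3, CH2Cl2, 0 °C
Reagents that add atoms: none
Why: Buffered Dess–Martin oxidation of the allylic alcohol should give the Z-enal without Z-to-E isomerisation if the product is used directly.

Step 9
Reactants: 12 (2Z,6Z)-2-iodo-6-methyl-8-oxoocta-2,6-dien-1-yl (2R)-2-methylbutanoate; 13 tert-butyldimethyl(prop-2-yn-1-yloxy)silane
Product: 16 (2Z,6Z,8S,9E)-11-(tert-butyldimethylsilyloxy)-8-hydroxy-2-iodo-6-methylundeca-2,6,9-trien-1-yl (2R)-2-methylbutanoate, via alkenylborane 14 (not isolated), via alkenylzinc 15 (not isolated)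
Conditions: 13, Cy2BH, PhMe, 0 to 23 °C; Me2Zn, −78 °C; (−)-MIB (5 mol%); then 12, −10 °C; aq. NH4Cl
Reagents that add atoms: tert-butyldimethyl(prop-2-yn-1-yloxy)silane 13, C#CCO[Si](C)(C)C(C)(C)C
Why: Syn-hydroboration fixes the E-alkene, boron-to-zinc transmetalation gives an alkenylzinc that ignores the alkenyl iodide and the ester, and amino-alcohol-catalysed enantioselective addition to the Si face of the enal should set C6 (8S in this chain numbering).

Step 10
Reactants: 16 (2Z,6Z,8S,9E)-11-(tert-butyldimethylsilyloxy)-8-hydroxy-2-iodo-6-methylundeca-2,6,9-trien-1-yl (2R)-2-methylbutanoate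
Product: 17 (2Z,6Z,8R)-8-hydroxy-2-iodo-6-methyl-8-[(2R,3R)-3-{[(tert-butyldimethylsilyl)oxy]methyl}oxiran-2-yl]octa-2,6-dien-1-yl (2R)-2-methylbutanoate
Conditions: Ti(OiPr)4, D-(−)-DIPT, t-BuOOH, 4 Å MS, CH2Cl2, −20 °C
Reagents that add atoms: tert-butyl hydroperoxide, CC(C)(C)OO
Why: Sharpless asymmetric epoxidation in the matched sense should epoxidise only the E-disubstituted alkene (the other allylic alkene carries a cis substituent and reacts slowly) and give the (7R,8R)-epoxide erythro to the C6 hydroxyl, while any minor C6 epimer is left behind as in a kinetic resolution.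

Step 11
Reactants: 17 (2Z,6Z,8R)-8-hydroxy-2-iodo-6-methyl-8-[(2R,3R)-3-{[(tert-butyldimethylsilyl)oxy]methyl}oxiran-2-yl]octa-2,6-dien-1-yl (2R)-2-methylbutanoate; 18 acryloyl chloride
Product: 19 (2Z,6Z,8R)-8-(acryloyloxy)-2-iodo-6-methyl-8-[(2R,3R)-3-{[(tert-butyldimethylsilyl)oxy]methyl}oxiran-2-yl]octa-2,6-dien-1-yl (2R)-2-methylbutanoate
Conditions: iPr2NEt, CH2Cl2, −40 to 0 °C
Reagents that add atoms: acryloyl chloride 18, C=CC(=O)Cl
Why: O-acylation of the secondary alcohol installs C11–C13 of the lactone as the acrylate tether, with no change at any stereocentre.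

Step 12
Reactants: 19 (2Z,6Z,8R)-8-(acryloyloxy)-2-iodo-6-methyl-8-[(2R,3R)-3-{[(tert-butyldimethylsilyl)oxy]methyl}oxiran-2-yl]octa-2,6-dien-1-yl (2R)-2-methylbutanoate
Product: 20 (2Z,6Z,8R)-8-(acryloyloxy)-8-[(2R,3R)-3-(hydroxymethyl)oxiran-2-yl]-2-iodo-6-methylocta-2,6-dien-1-yl (2R)-2-methylbutanoate
Conditions: HF·pyridine, pyridine, THF, 0 °C
Reagents that add atoms: none
Why: Buffered fluoride desilylation of the primary silyl ether should spare the epoxide, the acrylate and the ester.

Step 13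
Reactants: 20 (2Z,6Z,8R)-8-(acryloyloxy)-8-[(2R,3R)-3-(hydroxymethyl)oxiran-2-yl]-2-iodo-6-methylocta-2,6-dien-1-yl (2R)-2-methylbutanoate
Product: 21 (2Z,6Z,8R)-8-(acryloyloxy)-8-[(2R,3S)-3-formyloxiran-2-yl]-2-iodo-6-methylocta-2,6-dien-1-yl (2R)-2-methylbutanoate
Conditions: Dess–Martin periodinane, NaHCO3, CH2Cl2, 0 °C
Reagents that add atoms: none
Why: Dess–Martin oxidation of a 2,3-epoxy alcohol gives the configurationally stable α,β-epoxy aldehyde (the descriptor changes only through priorities).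

Step 14
Reactants: 21 (2Z,6Z,8R)-8-(acryloyloxy)-8-[(2R,3S)-3-formyloxiran-2-yl]-2-iodo-6-methylocta-2,6-dien-1-yl (2R)-2-methylbutanoate
Product: 22 (1(10)Z,4Z,6R,7R,8R,9R)-6-acryloyloxy-7,8-epoxy-9-hydroxy-14-[(2R)-2-methylbutanoyloxy]-11,12,13-trinorgermacra-1(10),4-diene
Conditions: CrCl2 (10 equiv), NiCl2 (cat.), DMSO/THF, 0.002 M, 23 °C
Reagents that add atoms: none
Why: In this Nozaki–Hiyama–Kishi macrocyclisation the alkenylchromium species formed with retention of the Z geometry should add only to the aldehyde, the two Z-alkenes pre-organise the chain for ten-membered ring closure, and Felkin–Anh (Cornforth) addition to the α,β-epoxy aldehyde should place the new C9 hydroxyl anti to the C8 epoxide oxygen (9R).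

Step 15
Reactants: 22 (1(10)Z,4Z,6R,7R,8R,9R)-6-acryloyloxy-7,8-epoxy-9-hydroxy-14-[(2R)-2-methylbutanoyloxy]-11,12,13-trinorgermacra-1(10),4-diene; 23 acetic anhydride
Product: 24 (1(10)Z,4Z,6R,7R,8R,9R)-9-acetoxy-6-acryloyloxy-7,8-epoxy-14-[(2R)-2-methylbutanoyloxy]-11,12,13-trinorgermacra-1(10),4-diene
Conditions: Ac2O, pyridine, DMAP (cat.), CH2Cl2, 0 °C
Reagents that add atoms: acetic anhydride 23, CC(=O)OC(C)=O
Why: Acetylation of the only free hydroxyl fixes the C9 acetate before the C8 hydroxyl exists, so the two oxygens never need to be told apart.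

Step 16
Reactants: 24 (1(10)Z,4Z,6R,7R,8R,9R)-9-acetoxy-6-acryloyloxy-7,8-epoxy-14-[(2R)-2-methylbutanoyloxy]-11,12,13-trinorgermacra-1(10),4-diene
Product: 27 (1(10)Z,4Z,6R,7R,8S,9R)-9-acetoxy-8-hydroxy-14-[(2R)-2-methylbutanoyloxy]germacra-1(10),4,11(13)-trien-12,6-olide (CNP0005248.2), via phosphonium enolate 25 (not isolated), via phosphonium alkoxide 26 (not isolated)
Conditions: PMe3 (0.3 equiv), t-BuOH, 23 to 40 °C, 0.01 M
Reagents that add atoms: none
Why: Proposed new method: PMe3 adds reversibly to the acrylate to give phosphonium enolate 25, whose α-carbon C11 attacks epoxide carbon C7 anti to the C7–O bond to give 26; proton transfer from C11 and E1cB loss of PMe3 then regenerate the C11=C13 methylene and the catalyst. The closest known reaction type is the phosphine-mediated intramolecular Morita–Baylis–Hillman alkylation of enones by tethered epoxides; new here are the acrylate ester as donor and the formation of a lactone. The γ-lactone ring (O–C6–C7–C11–C12) closes in the 5-exo-tet mode through the C11–C7 bond. C7 is set by stereospecific inversion at the epoxide carbon, so the (7R,8R)-epoxide from step 10 becomes 7R with C11 anti to the C8 oxygen, while C8 keeps its oxygen and geometry and appears as the free 8-hydroxyl (8S by priority change only). The step needs attack at C7 rather than C8 and survival of the neighbouring C9 acetate: the four-atom tether from O6 and the erythro arrangement, which holds O6 antiperiplanar to the breaking C7–O bond, secure the first, and the protic solvent, which protonates the C8 alkoxide before acyl transfer, the second.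

Compound list
1 | neryl acetate, (2Z)-3,7-dimethylocta-2,6-dien-1-yl acetate | CC(=O)OC/C=C(/C)CCC=C(C)C | starting material
2 | racemic 6,7-epoxyneryl acetate, (2Z)-5-(3,3-dimethyloxiran-2-yl)-3-methylpent-2-en-1-yl acetate | CC(=O)OC/C=C(/C)CCC1OC1(C)C | intermediate
3 | racemic (2Z)-6,7-dihydroxy-3,7-dimethyloct-2-en-1-yl acetate (diol, not isolated) | CC(=O)OC/C=C(/C)CCC(O)C(C)(C)O | intermediate
4 | (2Z)-3-methyl-6-oxohex-2-en-1-yl acetate | CC(=O)OC/C=C(/C)CCC=O | intermediate
5 | (triphenylphosphoranylidene)acetaldehyde | O=CC=P(c1ccccc1)(c1ccccc1)c1ccccc1 | starting material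
6 | (2Z,6E)-3-methyl-8-oxoocta-2,6-dien-1-yl acetate | CC(=O)OC/C=C(/C)CC/C=C/C=O | intermediate
7 | (2Z,6Z)-7-iodo-3-methyl-8-oxoocta-2,6-dien-1-yl acetate | CC(=O)OC/C=C(/C)CC/C=C(\I)C=O | intermediate
8 | (2Z,6Z)-8-hydroxy-7-iodo-3-methylocta-2,6-dien-1-yl acetate | CC(=O)OC/C=C(/C)CC/C=C(\I)CO | intermediate
9 | (2R)-2-methylbutanoic acid | CC[C@@H](C)C(=O)O | starting material
10 | (2Z,6Z)-8-acetoxy-2-iodo-6-methylocta-2,6-dien-1-yl (2R)-2-methylbutanoate | CC(=O)OC/C=C(/C)CC/C=C(\I)COC(=O)[C@H](C)CC | intermediate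
11 | (2Z,6Z)-8-hydroxy-2-iodo-6-methylocta-2,6-dien-1-yl (2R)-2-methylbutanoate | OC/C=C(/C)CC/C=C(\I)COC(=O)[C@H](C)CC | intermediate
12 | (2Z,6Z)-2-iodo-6-methyl-8-oxoocta-2,6-dien-1-yl (2R)-2-methylbutanoate | O=C/C=C(/C)CC/C=C(\I)COC(=O)[C@H](C)CC | intermediate
13 | tert-butyldimethyl(prop-2-yn-1-yloxy)silane | C#CCO[Si](C)(C)C(C)(C)C | starting material
14 | (E)-[3-(tert-butyldimethylsilyloxy)prop-1-en-1-yl]dicyclohexylborane (not isolated) | CC(C)(C)[Si](C)(C)OC/C=C/B(C1CCCCC1)C1CCCCC1 | intermediate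
15 | (E)-[3-(tert-butyldimethylsilyloxy)prop-1-en-1-yl](methyl)zinc (not isolated) | CC(C)(C)[Si](C)(C)OC/C=C/[Zn]C | intermediate
16 | (2Z,6Z,8S,9E)-11-(tert-butyldimethylsilyloxy)-8-hydroxy-2-iodo-6-methylundeca-2,6,9-trien-1-yl (2R)-2-methylbutanoate | CC(C)(C)[Si](C)(C)OC/C=C/[C@H](O)/C=C(/C)CC/C=C(\I)COC(=O)[C@H](C)CC | intermediate
17 | (2Z,6Z,8R)-8-hydroxy-2-iodo-6-methyl-8-[(2R,3R)-3-{[(tert-butyldimethylsilyl)oxy]methyl}oxiran-2-yl]octa-2,6-dien-1-yl (2R)-2-methylbutanoate (erythro, trans-epoxide) | CC(C)(C)[Si](C)(C)OC[C@H]1O[C@@H]1[C@H](O)/C=C(/C)CC/C=C(\I)COC(=O)[C@H](C)CC | intermediate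
18 | acryloyl chloride | C=CC(=O)Cl | starting material
19 | (2Z,6Z,8R)-8-(acryloyloxy)-2-iodo-6-methyl-8-[(2R,3R)-3-{[(tert-butyldimethylsilyl)oxy]methyl}oxiran-2-yl]octa-2,6-dien-1-yl (2R)-2-methylbutanoate | CC(C)(C)[Si](C)(C)OC[C@H]1O[C@@H]1[C@H](OC(=O)C=C)/C=C(/C)CC/C=C(\I)COC(=O)[C@H](C)CC | intermediate
20 | (2Z,6Z,8R)-8-(acryloyloxy)-8-[(2R,3R)-3-(hydroxymethyl)oxiran-2-yl]-2-iodo-6-methylocta-2,6-dien-1-yl (2R)-2-methylbutanoate | OC[C@H]1O[C@@H]1[C@H](OC(=O)C=C)/C=C(/C)CC/C=C(\I)COC(=O)[C@H](C)CC | intermediate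
21 | (2Z,6Z,8R)-8-(acryloyloxy)-8-[(2R,3S)-3-formyloxiran-2-yl]-2-iodo-6-methylocta-2,6-dien-1-yl (2R)-2-methylbutanoate | O=C[C@H]1O[C@@H]1[C@H](OC(=O)C=C)/C=C(/C)CC/C=C(\I)COC(=O)[C@H](C)CC | intermediate
22 | (1(10)Z,4Z,6R,7R,8R,9R)-6-acryloyloxy-7,8-epoxy-9-hydroxy-14-[(2R)-2-methylbutanoyloxy]-11,12,13-trinorgermacra-1(10),4-diene (ten-membered carbocycle, trans-epoxide) | O[C@H]1[C@H]2O[C@@H]2[C@H](OC(=O)C=C)/C=C(/C)CC/C=C1/COC(=O)[C@H](C)CC | intermediate
23 | acetic anhydride | CC(=O)OC(C)=O | starting material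
24 | (1(10)Z,4Z,6R,7R,8R,9R)-9-acetoxy-6-acryloyloxy-7,8-epoxy-14-[(2R)-2-methylbutanoyloxy]-11,12,13-trinorgermacra-1(10),4-diene | CC(=O)O[C@H]1[C@H]2O[C@@H]2[C@H](OC(=O)C=C)/C=C(/C)CC/C=C1/COC(=O)[C@H](C)CC | intermediate
25 | zwitterionic phosphonium enolate from addition of PMe3 to the acrylate of 24 (not isolated) | CC(=O)O[C@H]1[C@H]2O[C@@H]2[C@H](OC([O-])=CC[P+](C)(C)C)/C=C(/C)CC/C=C1/COC(=O)[C@H](C)CC | intermediate
26 | zwitterionic 13-(trimethylphosphonio)-11,13-dihydro lactone with C8 alkoxide, C11 unassigned (not isolated) | C[P+](C)(C)CC1C(=O)O[C@@H]2/C=C(/C)CC/C=C(/COC(=O)[C@H](C)CC)[C@@H](OC(C)=O)[C@@H]([O-])[C@@H]12 | intermediate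
27 | (1(10)Z,4Z,6R,7R,8S,9R)-9-acetoxy-8-hydroxy-14-[(2R)-2-methylbutanoyloxy]germacra-1(10),4,11(13)-trien-12,6-olide (CNP0005248.2) | C=C1C(=O)O[C@@H]2/C=C(/C)CC/C=C(/COC(=O)[C@H](C)CC)[C@@H](OC(C)=O)[C@@H](O)[C@@H]12 | target

Total step count: 16. Longest linear sequence: 16 steps (1 to 27); all other inputs are purchased.

Steps most likely to fail

1. Step 16 (proposed new method). What may go wrong: the phosphonium enolate may be protonated, or the acrylate may oligomerise, faster than C11 alkylates the disubstituted epoxide. The transient C8 alkoxide may also take the acetyl group from O9. Fallback by known chemistry, setting out from 17 and returning at 27: 17 would be esterified with diethylphosphonoacetic acid (DCC, DMAP) to the phosphonoacetate F1. F1 would pass through the operations of steps 12 to 15: desilylation to the primary alcohol F2, oxidation to the epoxy aldehyde F3, chromium-mediated ring closure to the macrocyclic alcohol F4 and acetylation to the macrocyclic acetate F5. KOtBu (1 equiv, THF, 0 to 40 °C) would deprotonate only the phosphonoacetate. The stabilised carbanion should open the epoxide at C7 in the 5-exo mode, the carbanion–epoxide alkylation known from the Wadsworth–Emmons cyclopropanation, to give the α-phosphono lactone F6. Paraformaldehyde added to the same flask would then effect Horner–Wadsworth–Emmons methylenation to 27.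

2. Step 14. What may go wrong: slow closure of the ten-membered ring may allow oligomerisation, loss of the allylic carboxylate from the alkenylchromium species or reduction of the epoxy aldehyde, and the ring constraint may override Felkin–Anh control so that facial selectivity at C9 is poor or reversed. Fallback, setting out from 21 and returning at 22: the closure would be accepted as a mixture of 22 and its C9 epimer, the 9-epi alcohol F7. The mixture would be oxidised (Dess–Martin periodinane) to the ring epoxy enone F8. Chelation-controlled reduction (Zn(BH4)2, Et2O, −20 °C; zinc bridges the ketone and epoxide oxygens) should then return the erythro alcohol 22. C9 is thus set by reagent-controlled reduction of a ring ketone and not by the carbon–carbon bond formation.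

3. Step 9. What may go wrong: enantioface discrimination by the amino-alcohol catalyst may be modest for a β,β-disubstituted Z-enal, with competing Z-to-E isomerisation of 12 or methyl transfer. Fallback, setting out from 12 and returning at 17: the alkenylzinc 15 would be added without the chiral ligand to give 16 together with its C6 epimer, the (8R)-alcohol F9. The mixture would be submitted to the Sharpless epoxidation of step 10 under kinetic-resolution conditions (D-(−)-DIPT, 0.6 equiv t-BuOOH). Only the (8S)-alcohol should be epoxidised, giving 17 and leaving F9 to be separated. C6 is thus set by resolution and not by asymmetric addition.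

Further compounds
F1 | step 16 | (2Z,6Z,8R)-8-[(diethoxyphosphoryl)acetoxy]-2-iodo-6-methyl-8-[(2R,3R)-3-{[(tert-butyldimethylsilyl)oxy]methyl}oxiran-2-yl]octa-2,6-dien-1-yl (2R)-2-methylbutanoate | CC(C)(C)[Si](C)(C)OC[C@H]1O[C@@H]1[C@H](OC(=O)CP(=O)(OCC)OCC)/C=C(/C)CC/C=C(\I)COC(=O)[C@H](C)CC
F2 | step 16 | primary alcohol from desilylation of F1 | OC[C@H]1O[C@@H]1[C@H](OC(=O)CP(=O)(OCC)OCC)/C=C(/C)CC/C=C(\I)COC(=O)[C@H](C)CC
F3 | step 16 | epoxy aldehyde from oxidation of F2 | O=C[C@H]1O[C@@H]1[C@H](OC(=O)CP(=O)(OCC)OCC)/C=C(/C)CC/C=C(\I)COC(=O)[C@H](C)CC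
F4 | step 16 | (1(10)Z,4Z,6R,7R,8R,9R)-6-[(diethoxyphosphoryl)acetoxy]-7,8-epoxy-9-hydroxy-14-[(2R)-2-methylbutanoyloxy]-11,12,13-trinorgermacra-1(10),4-diene | O[C@H]1[C@H]2O[C@@H]2[C@H](OC(=O)CP(=O)(OCC)OCC)/C=C(/C)CC/C=C1/COC(=O)[C@H](C)CC
F5 | step 16 | 9-acetate of F4 | CC(=O)O[C@H]1[C@H]2O[C@@H]2[C@H](OC(=O)CP(=O)(OCC)OCC)/C=C(/C)CC/C=C1/COC(=O)[C@H](C)CC
F6 | step 16 | 11-(diethoxyphosphoryl)-13-nor lactone, (6R,7R,8S,9R), C11 unassigned | CCOP(=O)(OCC)C1C(=O)O[C@@H]2/C=C(/C)CC/C=C(/COC(=O)[C@H](C)CC)[C@@H](OC(C)=O)[C@@H](O)[C@@H]12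
F7 | step 14 | 9-epi alcohol, (6R,7R,8R,9S)-epimer of 22 | O[C@@H]1[C@H]2O[C@@H]2[C@H](OC(=O)C=C)/C=C(/C)CC/C=C1/COC(=O)[C@H](C)CC
F8 | step 14 | (1(10)Z,4Z,6R,7R,8S)-6-acryloyloxy-7,8-epoxy-14-[(2R)-2-methylbutanoyloxy]-11,12,13-trinorgermacra-1(10),4-dien-9-one | O=C1[C@H]2O[C@@H]2[C@H](OC(=O)C=C)/C=C(/C)CC/C=C1/COC(=O)[C@H](C)CC
F9 | step 9 | (2Z,6Z,8R,9E)-11-(tert-butyldimethylsilyloxy)-8-hydroxy-2-iodo-6-methylundeca-2,6,9-trien-1-yl (2R)-2-methylbutanoate | CC(C)(C)[Si](C)(C)OC/C=C/[C@@H](O)/C=C(/C)CC/C=C(\I)COC(=O)[C@H](C)CC
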